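**Plan**

- Numbering used throughout: the cyclohexene is C1 (quaternary; CH3 and styryl) – C2 (H, indolyl) – C3=C4(CH3) – C5 – C6, and the styryl alkene is Cα=Cβ. The ring alkene C3=C4 and the exocyclic alkene Cα=Cβ sit on the neighbouring carbons C2 and C1, so cutting both and re-pairing the four carbons gives a cyclobutene (C1–C2–C3=Cα) that carries a tethered trisubstituted styrene C4(CH3)=Cβ(H)–aryl on C1.
- Further cuts: cyclobutene to cyclobutanone (enol triflate reduction); cyclobutanone to a keteniminium [2+2] (bonds C1–Cα and C2–C3); aryl–C2 and aryl–Cβ to two Suzuki couplings on (1E,5E)-1,6-diiodo-2,5-dimethylhexa-1,5-diene from hexa-1,5-diyne; the aryl unit to 5-bromoisatin and prenyl bromide.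
- Forward order: aryl boronate (steps 1–4), diiodide (5), first coupling (6), four-membered ring (7, 8), second coupling (9), cyclobutene (10, 11), six-membered ring by metathesis (12), desilylation (13).
- Stereochemistry: aryl cis to methyl on the four-membered ring comes from suprafacial [2+2] on the (E)-alkene, and the absolute configuration from a C2-symmetric pyrrolidine auxiliary. Both centres pass unchanged through the metathesis. Alkene geometries come from syn-carboalumination (retained in iodination and coupling) and from the metathesis itself.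

Key step: step 12

Remark: Ar stands for 3-(2-methylbut-3-en-2-yl)-1-(triisopropylsilyl)-1H-indol-5-yl throughout.
Assumption: the auxiliary enantiomer is taken to be the one that delivers the (2S,3S)-cyclobutanone.
Assumption: the donor-substituted styrene reacts through its methyl-bearing carbon, so the carbonyl carbon of 18 is bonded to the quaternary carbon.

**Step 1**
Reactants: 1 5-bromoisatin; 2 1-bromo-3-methylbut-2-ene
Product: 4 rac-5-bromo-3-hydroxy-3-(2-methylbut-3-en-2-yl)indolin-2-one, via prenylzinc bromide 3 (not isolated)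
Conditions: Zn dust, THF/sat. aq. NH4Cl, 0 °C → rt
Reagents that add atoms: none
Why: Zinc Barbier allylation, in which the prenylzinc species adds through its γ-carbon to the more electrophilic C3 ketone and so installs the 1,1-dimethylallyl group; the carbinol configuration is irrelevant because this carbon becomes sp2 in step 2.

**Step 2**
Reactants: 4 rac-5-bromo-3-hydroxy-3-(2-methylbut-3-en-2-yl)indolin-2-one
Product: 5 5-bromo-3-(2-methylbut-3-en-2-yl)-1H-indole
Conditions: LiAlH4, THF, 0 °C → reflux; aqueous work-up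
Reagents that add atoms: none
Why: Reductive aromatisation of a 3-alkyl-3-hydroxyoxindole, in which hydride reduces the lactam carbonyl and the resulting hydroxyindoline loses both oxygens to give the 3-alkylindole, while the aryl bromide and the uncatalysed terminal alkene should not react.

**Step 3**
Reactants: 5 5-bromo-3-(2-methylbut-3-en-2-yl)-1H-indole
Product: 7 5-bromo-3-(2-methylbut-3-en-2-yl)-1-(triisopropylsilyl)-1H-indole, via sodium indolide 6 (not isolated)
Conditions: NaH, THF, 0 °C; then TIPSCl, 0 °C → rt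
Reagents that add atoms: chlorotriisopropylsilane, CC(C)[Si](Cl)(C(C)C)C(C)C
Why: N-silylation of the indolide anion; the bulky silyl group blocks N–H, shields C2 against the electrophiles of step 8 and tolerates the bases and palladium steps that follow.

**Step 4**
Reactants: 7 5-bromo-3-(2-methylbut-3-en-2-yl)-1-(triisopropylsilyl)-1H-indole
Product: 8 3-(2-methylbut-3-en-2-yl)-5-(4,4,5,5-tetramethyl-1,3,2-dioxaborolan-2-yl)-1-(triisopropylsilyl)-1H-indole (Ar–Bpin)
Conditions: B2pin2, Pd(dppf)Cl2 (cat.), KOAc, 1,4-dioxane, 90 °C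
Reagents that add atoms: bis(pinacolato)diboron, CC1(C)OB(OC1(C)C)B1OC(C)(C)C(C)(C)O1
Why: Miyaura borylation of an aryl bromide under weakly basic conditions that leave the N–Si bond and the terminal alkene alone.

**Step 5**
Reactants: 9 hexa-1,5-diyne
Product: 11 (1E,5E)-1,6-diiodo-2,5-dimethylhexa-1,5-diene, via bis(dimethylalanyl)diene 10 (not isolated)
Conditions: AlMe3 (4 equiv), Cp2ZrCl2 (0.5 equiv), CH2Cl2, 0 °C → rt; then I2, THF, −30 → 0 °C
Reagents that add atoms: trimethylaluminium, C[Al](C)C; iodine, II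
Why: Two-fold Negishi zirconium-catalysed methylalumination, a syn addition with aluminium on the terminal carbon, followed by iodinolysis with retention, fixes both trisubstituted alkenes as E.

**Step 6**
Reactants: 11 (1E,5E)-1,6-diiodo-2,5-dimethylhexa-1,5-diene (3 equiv, excess recovered); 8 Ar–Bpin
Product: 12 5-[(1E,5E)-6-iodo-2,5-dimethylhexa-1,5-dien-1-yl]-3-(2-methylbut-3-en-2-yl)-1-(triisopropylsilyl)-1H-indole
Conditions: Pd(dppf)Cl2 (cat.), aq. K3PO4, THF, rt → 45 °C
Reagents that add atoms: none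
Why: Suzuki–Miyaura coupling with retention of alkene geometry; the excess of the symmetric diiodide should hold the coupling at the mono stage and so differentiate the two ends before the ring is built.

**Step 7**
Reactants: 13 trans-2,5-dimethylpyrrolidine; 14 acetyl chloride
Product: 15 1-(trans-2,5-dimethylpyrrolidin-1-yl)ethan-1-one
Conditions: Et3N, CH2Cl2, 0 °C → rt
Reagents that add atoms: none
Why: Simple N-acylation of a secondary amine that does not touch the two stereocentres of the auxiliary.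

**Step 8**
Reactants: 12 iodo-diene; 15 1-(trans-2,5-dimethylpyrrolidin-1-yl)ethan-1-one (the enantiomer that gives the (2S,3S)-cyclobutanone)
Product: 18 (2S,3S)-3-Ar-2-[(3E)-4-iodo-3-methylbut-3-en-1-yl]-2-methylcyclobutan-1-one, via keteniminium triflate 16 (not isolated), via cyclobutaniminium triflate 17 (not isolated)
Conditions: 15 (1.2 equiv), Tf2O (1.1 equiv), 2,4,6-collidine, CH2Cl2, −20 °C → rt; then aq. NaHCO3, rt
Reagents that add atoms: water, O
Why: Ghosez keteniminium–alkene [2+2], in which the electron-rich styrene attacks the central carbon of 16 through its methyl-bearing carbon and the enamine carbon closes on the benzylic position, so addition is suprafacial on the (E)-alkene (aryl cis to methyl), the C2-symmetric pyrrolidine differentiates the two alkene faces and sets the absolute configuration at both new centres, and the vinyl iodide, the hindered 1,1-dimethylallyl vinyl group and the TIPS-shielded indole C2 are too poor as nucleophiles to compete.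

**Step 9**
Reactants: 18 iodo-cyclobutanone; 8 Ar–Bpin
Product: 19 (2S,3S)-3-Ar-2-[(3E)-4-Ar-3-methylbut-3-en-1-yl]-2-methylcyclobutan-1-one
Conditions: Pd(dppf)Cl2 (cat.), aq. K3PO4, THF, 40 °C
Reagents that add atoms: none
Why: Suzuki–Miyaura coupling of the (E)-vinyl iodide with retention installs the second aryl group as the trisubstituted styrene; the ketone has no epimerisable stereocentre (C2 is quaternary and C3 is β to the carbonyl).

**Step 10**
Reactants: 19 bis-aryl cyclobutanone
Product: 21 (3S,4S)-3-Ar-4-[(3E)-4-Ar-3-methylbut-3-en-1-yl]-4-methylcyclobut-1-en-1-yl trifluoromethanesulfonate, via potassium enolate 20 (not isolated)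
Conditions: KHMDS, THF, −78 °C; then PhNTf2, −78 → 0 °C; aq. NH4Cl
Reagents that add atoms: N-phenylbis(trifluoromethanesulfonimide), O=S(=O)(N(c1ccccc1)S(=O)(=O)C(F)(F)F)C(F)(F)F
Why: Enol triflate formation, where the enolate can only form toward the CH2 group because the other α-carbon is quaternary, and O-sulfonylation leaves both stereocentres untouched.

**Step 11**
Reactants: 21 cyclobutenyl triflate
Product: 22 (3R,4R)-3-Ar-4-[(3E)-4-Ar-3-methylbut-3-en-1-yl]-4-methylcyclobut-1-ene (aryl cis to methyl)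
Conditions: Pd(OAc)2 (cat.), PPh3, HCO2H, n-Bu3N, DMF, 50 °C
Reagents that add atoms: none
Why: Palladium-catalysed formate reduction of an enol triflate (oxidative addition, formate exchange, decarboxylation, C–H reductive elimination) replaces OTf by H and leaves the disubstituted cyclobutene alkene that becomes C3 and Cα.

**Step 12**
Reactants: 22 cyclobutene
Product: 23 5-[(1R,6R)-6-[(E)-2-Ar-ethenyl]-3,6-dimethylcyclohex-2-en-1-yl]-3-(2-methylbut-3-en-2-yl)-1-(triisopropylsilyl)-1H-indole
Conditions: Hoveyda–Grubbs II (5–10 mol%), toluene (0.005 M), 60–80 °C, argon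
Reagents that add atoms: none
Why: Proposed new method: a ring-rearrangement metathesis whose chain carrier is the indol-5-ylmethylidene ruthenium complex, which adds across the strained C3=Cα bond of 22 with ruthenium at C3, cycloreverts to leave Cα=Cβ(H)–Ar on C1, and whose C3 alkylidene then engages the tethered C4(CH3)=CH–Ar alkene through a second ruthenacyclobutane to form C3=C4 and hand the same arylidene to the next molecule of 22. The closest known reaction types are the ring-opening/ring-closing metathesis of cyclobutenes bearing a tethered terminal alkene and ring-closing metathesis onto trisubstituted alkenes with second-generation catalysts; the combination with a trisubstituted styrene as acceptor and a relayed arylidene has not been shown. The cyclohexene is closed by ring-closing metathesis (cycloreversion of a ruthenacyclobutane spanning C3 and C4), and since no atoms are lost the overall change is an isomerisation driven by release of cyclobutene strain. No stereocentre is formed: C1 and C2 are not touched, and the cis aryl/methyl relation of 22 maps onto the (1R,6R) arrangement in which the aryl group is cis to the new styryl group. The step needs ring opening with ruthenium at C3 (the other sense would close a cyclopentene) and E geometry at Cα=Cβ, both of which the bulk of the quaternary C1 next to Cα should favour, while high dilution suppresses ring-opening oligomerisation and the vinyl groups on the quaternary 1,1-dimethylallyl carbons are too hindered to compete.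

**Step 13**
Reactants: 23 bis-silylated product
Product: 24 5-[(1R,6R)-3,6-dimethyl-6-{(E)-2-[3-(2-methylbut-3-en-2-yl)-1H-indol-5-yl]ethenyl}cyclohex-2-en-1-yl]-3-(2-methylbut-3-en-2-yl)-1H-indole (target)
Conditions: TBAF, THF, 0 °C → rt
Reagents that add atoms: none
Why: Fluoride-induced cleavage of both N–Si bonds, which affects no alkene and no stereocentre.

**Compound list**

1 | 5-bromoisatin (5-bromo-1H-indole-2,3-dione) | O=C1Nc2ccc(Br)cc2C1=O | starting material
2 | 1-bromo-3-methylbut-2-ene (prenyl bromide) | CC(C)=CCBr | starting material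
3 | (3-methylbut-2-en-1-yl)zinc bromide | CC(C)=CC[Zn]Br | intermediate (not isolated)
4 | rac-5-bromo-3-hydroxy-3-(2-methylbut-3-en-2-yl)indolin-2-one | C=CC(C)(C)C1(O)C(=O)Nc2ccc(Br)cc21 | intermediate
5 | 5-bromo-3-(2-methylbut-3-en-2-yl)-1H-indole | C=CC(C)(C)c1c[nH]c2ccc(Br)cc12 | intermediate
6 | sodium 5-bromo-3-(2-methylbut-3-en-2-yl)indol-1-ide | C=CC(C)(C)c1c[n-]c2ccc(Br)cc12.[Na+] | intermediate (not isolated)
7 | 5-bromo-3-(2-methylbut-3-en-2-yl)-1-(triisopropylsilyl)-1H-indole | C=CC(C)(C)c1cn([Si](C(C)C)(C(C)C)C(C)C)c2ccc(Br)cc12 | intermediate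
8 | 3-(2-methylbut-3-en-2-yl)-5-(4,4,5,5-tetramethyl-1,3,2-dioxaborolan-2-yl)-1-(triisopropylsilyl)-1H-indole | C=CC(C)(C)c1cn([Si](C(C)C)(C(C)C)C(C)C)c2ccc(B3OC(C)(C)C(C)(C)O3)cc12 | intermediate
9 | hexa-1,5-diyne | C#CCCC#C | starting material
10 | (1E,5E)-(2,5-dimethylhexa-1,5-diene-1,6-diyl)bis(dimethylalane) | C[Al](C)/C=C(\C)CC/C(C)=C/[Al](C)C | intermediate (not isolated)
11 | (1E,5E)-1,6-diiodo-2,5-dimethylhexa-1,5-diene | I/C=C(\C)CC/C(C)=C/I | intermediate
12 | 5-[(1E,5E)-6-iodo-2,5-dimethylhexa-1,5-dien-1-yl]-3-(2-methylbut-3-en-2-yl)-1-(triisopropylsilyl)-1H-indole | C=CC(C)(C)c1cn([Si](C(C)C)(C(C)C)C(C)C)c2ccc(/C=C(\C)CC/C(C)=C/I)cc12 | intermediate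
13 | trans-2,5-dimethylpyrrolidine (one enantiomer; auxiliary stereochemistry not shown here or in 15–17) | CC1CCC(C)N1 | starting material
14 | acetyl chloride | CC(Cl)=O | starting material
15 | 1-(trans-2,5-dimethylpyrrolidin-1-yl)ethan-1-one | CC1CCC(C)N1C(C)=O | intermediate
16 | trans-1-ethenylidene-2,5-dimethylpyrrolidin-1-ium trifluoromethanesulfonate | C=C=[N+]1C(C)CCC1C.[O-]S(=O)(=O)C(F)(F)F | intermediate (not isolated)
17 | 1-{(2S,3S)-3-Ar-2-[(3E)-4-iodo-3-methylbut-3-en-1-yl]-2-methylcyclobutylidene}-trans-2,5-dimethylpyrrolidin-1-ium trifluoromethanesulfonate | I/C=C(\C)CC[C@]3(C)C(=[N+]4C(C)CCC4C)C[C@H]3c5ccc6c(c5)c(C(C)(C)C=C)cn6[Si](C(C)C)(C(C)C)C(C)C.[O-]S(=O)(=O)C(F)(F)F | intermediate (not isolated)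
18 | (2S,3S)-3-Ar-2-[(3E)-4-iodo-3-methylbut-3-en-1-yl]-2-methylcyclobutan-1-one | I/C=C(\C)CC[C@]3(C)C(=O)C[C@H]3c5ccc6c(c5)c(C(C)(C)C=C)cn6[Si](C(C)C)(C(C)C)C(C)C | intermediate
19 | (2S,3S)-3-Ar-2-[(3E)-4-Ar-3-methylbut-3-en-1-yl]-2-methylcyclobutan-1-one | C=CC(C)(C)c1cn([Si](C(C)C)(C(C)C)C(C)C)c2ccc(/C=C(\C)CC[C@]3(C)C(=O)C[C@H]3c5ccc6c(c5)c(C(C)(C)C=C)cn6[Si](C(C)C)(C(C)C)C(C)C)cc12 | intermediate
20 | potassium (3S,4S)-3-Ar-4-[(3E)-4-Ar-3-methylbut-3-en-1-yl]-4-methylcyclobut-1-en-1-olate | C=CC(C)(C)c1cn([Si](C(C)C)(C(C)C)C(C)C)c2ccc(/C=C(\C)CC[C@]3(C)C([O-])=C[C@H]3c5ccc6c(c5)c(C(C)(C)C=C)cn6[Si](C(C)C)(C(C)C)C(C)C)cc12.[K+] | intermediate (not isolated)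
21 | (3S,4S)-3-Ar-4-[(3E)-4-Ar-3-methylbut-3-en-1-yl]-4-methylcyclobut-1-en-1-yl trifluoromethanesulfonate | C=CC(C)(C)c1cn([Si](C(C)C)(C(C)C)C(C)C)c2ccc(/C=C(\C)CC[C@]3(C)C(OS(=O)(=O)C(F)(F)F)=C[C@H]3c5ccc6c(c5)c(C(C)(C)C=C)cn6[Si](C(C)C)(C(C)C)C(C)C)cc12 | intermediate
22 | (3R,4R)-3-Ar-4-[(3E)-4-Ar-3-methylbut-3-en-1-yl]-4-methylcyclobut-1-ene (aryl cis to methyl) | C=CC(C)(C)c1cn([Si](C(C)C)(C(C)C)C(C)C)c2ccc(/C=C(\C)CC[C@]3(C)C=C[C@H]3c5ccc6c(c5)c(C(C)(C)C=C)cn6[Si](C(C)C)(C(C)C)C(C)C)cc12 | intermediate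
23 | 5-[(1R,6R)-6-[(E)-2-Ar-ethenyl]-3,6-dimethylcyclohex-2-en-1-yl]-3-(2-methylbut-3-en-2-yl)-1-(triisopropylsilyl)-1H-indole | C=CC(C)(C)c1cn([Si](C(C)C)(C(C)C)C(C)C)c2ccc(/C=C/[C@@]3(C)CCC(C)=C[C@H]3c5ccc6c(c5)c(C(C)(C)C=C)cn6[Si](C(C)C)(C(C)C)C(C)C)cc12 | intermediate
24 | 5-[(1R,6R)-3,6-dimethyl-6-{(E)-2-[3-(2-methylbut-3-en-2-yl)-1H-indol-5-yl]ethenyl}cyclohex-2-en-1-yl]-3-(2-methylbut-3-en-2-yl)-1H-indole | C=CC(C)(C)c1c[nH]c2ccc(/C=C/[C@@]3(C)CCC(C)=C[C@H]3c3ccc4[nH]cc(C(C)(C)C=C)c4c3)cc12 | target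

**Step count and risks**

Total steps: 13. Longest linear sequence: 11 steps (1, 2, 3, 4, 6, 8, 9, 10, 11, 12, 13 from 5-bromoisatin).

Steps most likely to fail:

Step 12. The C3 alkylidene formed on ring opening may not close onto the trisubstituted styrene and may instead be consumed by further cyclobutene (oligomerisation). Ring opening may also take the opposite sense and close a cyclopentene, and the first turnover necessarily transfers the initiator's benzylidene in place of the indolylmethylidene, at most in the amount of the catalyst loading. The fallback sets out from iodide 18 and from bromide 7, and uses only established metathesis steps. Ketone 18 is deprotonated (KHMDS, THF, −78 °C) to the potassium enolate of 18 F1, which PhNTf2 converts into the iodo enol triflate (3S,4S)-3-Ar-4-[(3E)-4-iodo-3-methylbut-3-en-1-yl]-4-methylcyclobut-1-en-1-yl triflate F2. Pd(OAc)2/PPh3, HCO2H and n-Bu3N in DMF should remove both the triflate and the vinylic iodide to give (3R,4R)-3-Ar-4-methyl-4-(3-methylbut-3-en-1-yl)cyclobut-1-ene F3. Bromide 7 and vinylboronic acid pinacol ester (Pd(dppf)Cl2, aq. K3PO4, THF) give 5-ethenyl-3-(2-methylbut-3-en-2-yl)-1-(triisopropylsilyl)-1H-indole F4. F3 with excess F4 and Hoveyda–Grubbs II in toluene should then undergo the known ring-opening/ring-closing/cross-metathesis cascade, with closure onto a 1,1-disubstituted terminal alkene, the arylidene supplied by the vinylarene and ethene lost, and so come back to the route at 23.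

Step 8. Facial discrimination by the auxiliary may be poor for this acyclic trisubstituted alkene, and a long-lived benzylic cation could erode the transfer of alkene geometry. The fallback sets out from diene 12 and separates the enantiomers by a reagent-controlled reduction. N,N-Dimethylacetamide, Tf2O and collidine generate N,N-dimethylketeniminium triflate F5, which adds to 12 to give the racemic N,N-dimethylcyclobutaniminium triflate F6; aqueous NaHCO3 then gives the racemic ketone rac-18 F7. Reduction with (S)-Me-CBS and catecholborane (toluene, −78 °C; the borane does not hydroborate the alkenes at this temperature) should place the hydride on the same carbonyl face in both enantiomers and give two diastereomeric carbinols, the (1R,2S,3S)-cyclobutanol F8 and the (1R,2R,3R)-cyclobutanol F9, which are separable by chromatography. Dess–Martin oxidation of F8 returns enantiomerically enriched 18.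

Step 11. The cyclobutenylpalladium intermediate may add across the tethered styrene before formate delivers hydride, and palladium hydride may move the cyclobutene double bond into conjugation with the aryl group. The fallback sets out from ketone 19 and avoids palladium. TsNHNH2 in MeOH at rt gives the tosylhydrazone of 19 F10; LDA (3 equiv, THF, −78 °C → rt) should then effect a Shapiro reaction toward the only α-CH2 through the cyclobutenyllithium F11, which is protonated on work-up to give 22.

**Further compounds**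

F1 | step 12 | potassium (3S,4S)-3-Ar-4-[(3E)-4-iodo-3-methylbut-3-en-1-yl]-4-methylcyclobut-1-en-1-olate | I/C=C(\C)CC[C@]3(C)C([O-])=C[C@H]3c5ccc6c(c5)c(C(C)(C)C=C)cn6[Si](C(C)C)(C(C)C)C(C)C.[K+]
F2 | step 12 | (3S,4S)-3-Ar-4-[(3E)-4-iodo-3-methylbut-3-en-1-yl]-4-methylcyclobut-1-en-1-yl trifluoromethanesulfonate | I/C=C(\C)CC[C@]3(C)C(OS(=O)(=O)C(F)(F)F)=C[C@H]3c5ccc6c(c5)c(C(C)(C)C=C)cn6[Si](C(C)C)(C(C)C)C(C)C
F3 | step 12 | (3R,4R)-3-Ar-4-methyl-4-(3-methylbut-3-en-1-yl)cyclobut-1-ene | C=C(C)CC[C@]3(C)C=C[C@H]3c5ccc6c(c5)c(C(C)(C)C=C)cn6[Si](C(C)C)(C(C)C)C(C)C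
F4 | step 12 | 5-ethenyl-3-(2-methylbut-3-en-2-yl)-1-(triisopropylsilyl)-1H-indole | C=Cc1ccc2c(c1)c(C(C)(C)C=C)cn2[Si](C(C)C)(C(C)C)C(C)C
F5 | step 8 | N,N-dimethylketeniminium trifluoromethanesulfonate | C=C=[N+](C)C.[O-]S(=O)(=O)C(F)(F)F
F6 | step 8 | rac-N-{(2S*,3S*)-3-Ar-2-[(3E)-4-iodo-3-methylbut-3-en-1-yl]-2-methylcyclobutylidene}-N-methylmethanaminium trifluoromethanesulfonate (racemate, one enantiomer drawn) | I/C=C(\C)CC[C@]3(C)C(=[N+](C)C)C[C@H]3c5ccc6c(c5)c(C(C)(C)C=C)cn6[Si](C(C)C)(C(C)C)C(C)C.[O-]S(=O)(=O)C(F)(F)F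
F7 | step 8 | rac-(2S*,3S*)-3-Ar-2-[(3E)-4-iodo-3-methylbut-3-en-1-yl]-2-methylcyclobutan-1-one (racemate, one enantiomer drawn) | I/C=C(\C)CC[C@]3(C)C(=O)C[C@H]3c5ccc6c(c5)c(C(C)(C)C=C)cn6[Si](C(C)C)(C(C)C)C(C)C
F8 | step 8 | (1R,2S,3S)-3-Ar-2-[(3E)-4-iodo-3-methylbut-3-en-1-yl]-2-methylcyclobutan-1-ol | I/C=C(\C)CC[C@]3(C)[C@H](O)C[C@H]3c5ccc6c(c5)c(C(C)(C)C=C)cn6[Si](C(C)C)(C(C)C)C(C)C
F9 | step 8 | (1R,2R,3R)-3-Ar-2-[(3E)-4-iodo-3-methylbut-3-en-1-yl]-2-methylcyclobutan-1-ol | I/C=C(\C)CC[C@@]3(C)[C@H](O)C[C@@H]3c5ccc6c(c5)c(C(C)(C)C=C)cn6[Si](C(C)C)(C(C)C)C(C)C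
F10 | step 11 | N′-{(2S,3S)-3-Ar-2-[(3E)-4-Ar-3-methylbut-3-en-1-yl]-2-methylcyclobutylidene}-4-methylbenzenesulfonohydrazide | C=CC(C)(C)c1cn([Si](C(C)C)(C(C)C)C(C)C)c2ccc(/C=C(\C)CC[C@]3(C)C(=NNS(=O)(=O)c4ccc(C)cc4)C[C@H]3c5ccc6c(c5)c(C(C)(C)C=C)cn6[Si](C(C)C)(C(C)C)C(C)C)cc12
F11 | step 11 | {(3S,4S)-3-Ar-4-[(3E)-4-Ar-3-methylbut-3-en-1-yl]-4-methylcyclobut-1-en-1-yl}lithium | C=CC(C)(C)c1cn([Si](C(C)C)(C(C)C)C(C)C)c2ccc(/C=C(\C)CC[C@]3(C)C([Li])=C[C@H]3c5ccc6c(c5)c(C(C)(C)C=C)cn6[Si](C(C)C)(C(C)C)C(C)C)cc12
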